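**Retrosynthetic overview**

1. The target is two perhydro-1-benzoxepine halves that differ only at the acetoxy carbon C-7 and are joined C-6–CH2–CH2–C-6'. The last steps are acetylation of both tertiary alcohols, desilylation and oxidation at C-3/C-3'. The CH2–CH2 bond comes from radical conjugate addition of a 6-iodomethyl half (axial 7-OH, from MeLi) to a 6-methylidene-7-ketone, whose ketone then becomes the equatorial 7'-OH by methylenation and hydration.
2. Both halves come from one bicyclic enone, made from a bicyclic β-keto ester by decarboxylative methylenation. The β-keto ester is the product of a (3+3) annulation of benzyl acetoacetate (C-6, C-7, C-8) with a diepoxygeranyl triflate: C-8–C-9 by dianion alkylation, then C-5a–C-6 and O-1–C-2 by a silyl-triflate-triggered epoxonium relay in the same flask.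
3. Enabling feature: in each cyclohexane ring C-7 is a latent ketone flanked by C-6 and C-8. The opposite edge C-9–C-9a(O)–C-5a(CH3) is the trace of a 2,3-epoxy alcohol whose oxygen, as O-1 of the oxepane, sits 1,5 to the oxygenated pair C-3/C-2(CH3)2. Each half is therefore an acetoacetate plus a twofold epoxidised geraniol.
4. Ring order in each half: oxepane first, then cyclohexanone, both in the annulation step; no ring is formed later.
5. The triflate comes from geraniol by Sharpless epoxidation, Shi epoxidation and triflation.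

Key step: step 4

Remarks. Locants follow 1-benzoxepine numbering: O-1, C-2 (CMe2), C-3, C-4, C-5, C-5a (quaternary, methyl), C-6, C-7 (carbinol carbon), C-8, C-9, C-9a (CH–O). Assumption: the C-3 configuration set in step 2 is erased in step 13; it is carried as (S), the sense expected from the L-series Shi ketone, so that the diepoxide is like-configured as in known polyepoxide cascades. Enone 10 is made once and used in steps 6 and 8. Compound 8 is a keto/enol and C-6 epimer mixture and is drawn as the 6S keto form.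

**Route**

Step 1
Reactants: 1 geraniol
Product: 2 (2S,3S)-2,3-epoxygeraniol
Conditions: Ti(OiPr)4 (5 mol%), L-(+)-diethyl tartrate (7 mol%), t-BuOOH, 4 Å molecular sieves, CH2Cl2, −20 °C
Reagents that add atoms: tert-butyl hydroperoxide, CC(C)(C)OO
Why: Sharpless asymmetric epoxidation: the allylic hydroxyl binds the titanium tartrate catalyst, which epoxidises only the 2,3-alkene and, with L-(+)-diethyl tartrate, sets both new centres as (2S,3S).

Step 2
Reactants: 2 (2S,3S)-2,3-epoxygeraniol
Product: 3 diepoxy alcohol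
Conditions: 1,2:4,5-di-O-isopropylidene-β-L-erythro-2,3-hexodiulo-2,6-pyranose (ent-Shi ketone, 30 mol%), KHSO5 (as 2KHSO5·KHSO4·K2SO4), K2CO3, Bu4NHSO4 (cat.), aq. Na2B4O7/Na2EDTA, MeCN/dimethoxymethane, 0 °C
Reagents that add atoms: potassium peroxymonosulfate, [K+].[O-]S(=O)(=O)OO
Why: Shi epoxidation: the chiral dioxirane attacks the remaining electron-rich trisubstituted alkene through a spiro transition state, and the L-series ketone is expected to give the (S) epoxide.

Step 3
Reactants: 3 diepoxy alcohol
Product: 4 diepoxy triflate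
Conditions: Tf2O, 2,6-lutidine, CH2Cl2, −78 °C; cold filtration through silica, used at once
Reagents that add atoms: trifluoromethanesulfonic anhydride, O=S(=O)(OS(=O)(=O)C(F)(F)F)C(F)(F)F
Why: Sulfonylation of the primary alcohol with triflic anhydride and a hindered pyridine base at low temperature gives the primary triflate without touching the epoxides or any stereocentre.

Step 4
Reactants: 4 diepoxy triflate and 5 benzyl acetoacetate
Product: 8 benzyl (3S,5aS,6S,9aS)-3-[(tert-butyldimethylsilyl)oxy]-2,2,5a-trimethyl-7-oxodecahydro-1-benzoxepine-6-carboxylate, via keto ester enolate 6 (not isolated), via enol silane 7 (not isolated)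
Conditions: 5, NaH then n-BuLi, THF, 0 °C; 4, −78 °C; THF replaced by CH2Cl2; 2,6-di-tert-butyl-4-methylpyridine, TBSOTf (2.5 equiv), −78 °C; aq. NaHCO3
Reagents that add atoms: tert-butyldimethylsilyl trifluoromethanesulfonate, CC(C)(C)[Si](C)(C)OS(=O)(=O)C(F)(F)F
Why: Proposed new method: the γ-carbon of the acetoacetate dianion displaces the primary triflate (bond C-8–C-9), the remaining enolate is O-silylated by the first equivalent of TBSOTf, and silylation of the terminal epoxide then lets the inner epoxide oxygen open it at the gem-dimethyl carbon to a bicyclic epoxonium ion, which the enol silane carbon opens at its tertiary carbon C-5a (bond C-5a–C-6) with return of the silyl cation, so the second stage is catalytic in silyl triflate. The closest known reactions are the Weiler dianion (3+3) annulation with 1,3-dihalides and the silyl-triflate-promoted tandem oxa/carbacyclisation of 1,5-diepoxides with enol silane terminators, here merged in one flask. The oxepane closes by endo attack of the epoxide oxygen on the gem-dimethyl carbon (seven-membered after the epoxonium C–O cleavage) and the cyclohexanone by 6-endo opening of the epoxonium ion through a chair transition state. C-9a keeps the Sharpless configuration, C-5a is set by inversion at the epoxide carbon (anti opening, hence the trans ring fusion with axial methyl), C-3 keeps the Shi configuration, and C-6 is epimerisable and becomes sp2 in step 5. The step needs γ- over α-alkylation (secured by the dianion), attack on the triflate before the epoxides (−78 °C), C- over O-capture of the cation (the enol oxygen is silylated) and tertiary-carbon regioselectivity in both epoxide openings (both distal epoxide carbons are fully substituted).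

Step 5
Reactants: 8 bicyclic β-keto ester
Product: 10 (3S,5aS,9aS)-3-[(tert-butyldimethylsilyl)oxy]-2,2,5a-trimethyl-6-methylideneoctahydro-1-benzoxepin-7(2H)-one, via keto acid 9 (not isolated)
Conditions: H2 (1 atm), 10% Pd/C, EtOAc, rt; then aq. CH2O, Et2NH, THF, 0 to 40 °C
Reagents that add atoms: formaldehyde, C=O
Why: Hydrogenolysis of the benzyl ester and decarboxylative Mannich condensation of the β-keto acid with formaldehyde (Mannich base, then loss of CO2 and amine) place the methylidene group only at C-6, where the carboxyl group sat.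

Step 6
Reactants: 10 bicyclic enone
Product: 11 (3S,5aS,7R,9aS)-3-[(tert-butyldimethylsilyl)oxy]-2,2,5a,7-tetramethyl-6-methylidenedecahydro-1-benzoxepin-7-ol
Conditions: MeLi, Et2O, −78 °C; H2O
Reagents that add atoms: methyllithium, [Li]C
Why: 1,2-Addition of methyllithium to the enone carbonyl: the axial C-5a methyl group shields the axial face of C-7, so methyl should enter equatorially and the new tertiary alcohol should be axial (7R).

Step 7
Reactants: 11 allylic alcohol
Product: 13 (3S,5aS,6S,7R,9aS)-3-[(tert-butyldimethylsilyl)oxy]-6-(iodomethyl)-2,2,5a,7-tetramethyldecahydro-1-benzoxepin-7-ol, via alkylborane 12 (not isolated)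
Conditions: 9-borabicyclo[3.3.1]nonane (2.5 equiv), THF, 60 °C; then I2, NaOMe, MeOH, 0 °C to rt
Reagents that add atoms: iodine, II
Why: Brown hydroboration–iodination: boron adds to the terminal carbon and hydrogen to C-6 from the face opposite the axial C-5a methyl and C-7 oxygen, which should set C-6 as 6S with the side chain equatorial, and iodine with methoxide cleaves the primary B–C bond to the iodide.

Step 8
Reactants: 13 iodide and 10 bicyclic enone
Product: 14 ethylene-bridged keto alcohol
Conditions: Bu3SnH (syringe pump), 2,2'-azobis(2-methylpropionitrile) (0.2 equiv), benzene, 80 °C; then 1,8-diazabicyclo[5.4.0]undec-7-ene (cat.), CH2Cl2, rt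
Reagents that add atoms: none
Why: Giese radical conjugate addition: the primary alkyl radical from the iodide adds to the unhindered methylidene carbon of the enone, and the new centre next to the ketone is brought by base equilibration to the stable arrangement with the side chain equatorial.

Step 9
Reactants: 14 keto alcohol
Product: 15 methylidene alcohol
Conditions: Ph3PCH3Br, KOtBu (excess), toluene, 90 °C
Reagents that add atoms: methyltriphenylphosphonium bromide (as its ylide), C[P+](c1ccccc1)(c1ccccc1)c1ccccc1.[Br-]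
Why: Wittig methylenation of the ketone with excess ylide at elevated temperature, a reaction that works on similarly hindered ring ketones; the adjacent centre stays in its thermodynamically preferred configuration.

Step 10
Reactants: 15 methylidene alcohol
Product: 16 bis-tertiary diol
Conditions: Co(acac)2 (20 mol%), PhSiH3, O2 (1 atm), i-PrOH, rt
Reagents that add atoms: oxygen, O=O
Why: Mukaiyama hydration (hydrogen atom transfer from a cobalt hydride, then oxygen capture): the tertiary C-7 radical should be trapped on its equatorial side because the syn-axial C-5a methyl group blocks the axial side, giving the equatorial (7S) alcohol with axial methyl.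

Step 11
Reactants: 16 diol
Product: 17 diacetate bis-silyl ether
Conditions: Ac2O, 4-(dimethylamino)pyridine, Et3N, 60 °C
Reagents that add atoms: acetic anhydride, CC(=O)OC(C)=O
Why: Nucleophile-catalysed acylation (Steglich type) under forcing conditions acetylates both hindered tertiary alcohols, the only free hydroxyl groups, without change at any stereocentre.

Step 12
Reactants: 17 diacetate bis-silyl ether
Product: 18 diacetate diol
Conditions: HF·pyridine, pyridine, THF, 0 °C to rt
Reagents that add atoms: none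
Why: Fluoride-induced cleavage of the two secondary silyl ethers under pyridine-buffered conditions that tertiary acetates tolerate.

Step 13
Reactants: 18 diacetate diol
Product: 19 target diketone diacetate
Conditions: Dess–Martin periodinane (1,1,1-triacetoxy-1,1-dihydro-1,2-benziodoxol-3(1H)-one), CH2Cl2, rt
Reagents that add atoms: none
Why: Dess–Martin oxidation converts both secondary alcohols into ketones under neutral conditions, removing the C-3 stereocentres and giving the target.

**Compound list**

1 | geraniol, (2E)-3,7-dimethylocta-2,6-dien-1-ol | CC(C)=CCC/C(C)=C/CO | starting material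
2 | [(2S,3S)-3-methyl-3-(4-methylpent-3-en-1-yl)oxiran-2-yl]methanol | OC[C@@H]1O[C@@]1(C)CCC=C(C)C | intermediate
3 | [(2S,3S)-3-{2-[(2S)-3,3-dimethyloxiran-2-yl]ethyl}-3-methyloxiran-2-yl]methanol | OC[C@@H]1O[C@@]1(C)CC[C@@H]1OC1(C)C | intermediate
4 | [(2S,3S)-3-{2-[(2S)-3,3-dimethyloxiran-2-yl]ethyl}-3-methyloxiran-2-yl]methyl trifluoromethanesulfonate | O=S(=O)(OC[C@@H]1O[C@@]1(C)CC[C@@H]1OC1(C)C)C(F)(F)F | intermediate
5 | benzyl 3-oxobutanoate (benzyl acetoacetate) | CC(=O)CC(=O)OCc1ccccc1 | starting material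
6 | benzyl 5-[(2S,3S)-3-{2-[(2S)-3,3-dimethyloxiran-2-yl]ethyl}-3-methyloxiran-2-yl]-3-oxopentanoate (present as its alkali metal enolate) | O=C(CC(=O)CC[C@@H]1O[C@@]1(C)CC[C@@H]1OC1(C)C)OCc1ccccc1 | intermediate
7 | benzyl (2Z)-3-[(tert-butyldimethylsilyl)oxy]-5-[(2S,3S)-3-{2-[(2S)-3,3-dimethyloxiran-2-yl]ethyl}-3-methyloxiran-2-yl]pent-2-enoate | O=C(OCc1ccccc1)/C=C(\O[Si](C)(C)C(C)(C)C)CC[C@@H]1O[C@@]1(C)CC[C@@H]1OC1(C)C | intermediate
8 | benzyl (3S,5aS,6S,9aS)-3-[(tert-butyldimethylsilyl)oxy]-2,2,5a-trimethyl-7-oxodecahydro-1-benzoxepine-6-carboxylate (trans-fused) | O=C1CC[C@@H]2OC(C)(C)[C@@H](O[Si](C)(C)C(C)(C)C)CC[C@@]2(C)[C@@H]1C(=O)OCc1ccccc1 | intermediate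
9 | (3S,5aS,6S,9aS)-3-[(tert-butyldimethylsilyl)oxy]-2,2,5a-trimethyl-7-oxodecahydro-1-benzoxepine-6-carboxylic acid | O=C1CC[C@@H]2OC(C)(C)[C@@H](O[Si](C)(C)C(C)(C)C)CC[C@@]2(C)[C@@H]1C(=O)O | intermediate
10 | (3S,5aS,9aS)-3-[(tert-butyldimethylsilyl)oxy]-2,2,5a-trimethyl-6-methylideneoctahydro-1-benzoxepin-7(2H)-one | O=C1CC[C@@H]2OC(C)(C)[C@@H](O[Si](C)(C)C(C)(C)C)CC[C@@]2(C)C1=C | intermediate
11 | (3S,5aS,7R,9aS)-3-[(tert-butyldimethylsilyl)oxy]-2,2,5a,7-tetramethyl-6-methylidenedecahydro-1-benzoxepin-7-ol (axial OH) | O[C@]1(C)CC[C@@H]2OC(C)(C)[C@@H](O[Si](C)(C)C(C)(C)C)CC[C@@]2(C)C1=C | intermediate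
12 | 9-({(3S,5aS,6S,7R,9aS)-7-[(9-borabicyclo[3.3.1]nonan-9-yl)oxy]-3-[(tert-butyldimethylsilyl)oxy]-2,2,5a,7-tetramethyldecahydro-1-benzoxepin-6-yl}methyl)-9-borabicyclo[3.3.1]nonane | B1(C2CCCC1CCC2)O[C@]1(C)CC[C@@H]2OC(C)(C)[C@@H](O[Si](C)(C)C(C)(C)C)CC[C@@]2(C)[C@@H]1CB1C2CCCC1CCC2 | intermediate
13 | (3S,5aS,6S,7R,9aS)-3-[(tert-butyldimethylsilyl)oxy]-6-(iodomethyl)-2,2,5a,7-tetramethyldecahydro-1-benzoxepin-7-ol | O[C@]1(C)CC[C@@H]2OC(C)(C)[C@@H](O[Si](C)(C)C(C)(C)C)CC[C@@]2(C)[C@@H]1CI | intermediate
14 | (3S,5aS,6S,9aS)-3-[(tert-butyldimethylsilyl)oxy]-6-{2-[(3S,5aS,6S,7R,9aS)-3-[(tert-butyldimethylsilyl)oxy]-7-hydroxy-2,2,5a,7-tetramethyldecahydro-1-benzoxepin-6-yl]ethyl}-2,2,5a-trimethyloctahydro-1-benzoxepin-7(2H)-one | O[C@]1(C)CC[C@@H]2OC(C)(C)[C@@H](O[Si](C)(C)C(C)(C)C)CC[C@@]2(C)[C@@H]1CC[C@H]1[C@]2(C)CC[C@H](O[Si](C)(C)C(C)(C)C)C(C)(C)O[C@H]2CCC1=O | intermediate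
15 | (3S,5aS,6S,7R,9aS)-3-[(tert-butyldimethylsilyl)oxy]-6-{2-[(3S,5aS,6R,9aS)-3-[(tert-butyldimethylsilyl)oxy]-2,2,5a-trimethyl-7-methylidenedecahydro-1-benzoxepin-6-yl]ethyl}-2,2,5a,7-tetramethyldecahydro-1-benzoxepin-7-ol | O[C@]1(C)CC[C@@H]2OC(C)(C)[C@@H](O[Si](C)(C)C(C)(C)C)CC[C@@]2(C)[C@@H]1CC[C@H]1[C@]2(C)CC[C@H](O[Si](C)(C)C(C)(C)C)C(C)(C)O[C@H]2CCC1=C | intermediate
16 | (3S,5aS,6S,7R,9aS)-3-[(tert-butyldimethylsilyl)oxy]-6-{2-[(3S,5aS,6S,7S,9aS)-3-[(tert-butyldimethylsilyl)oxy]-7-hydroxy-2,2,5a,7-tetramethyldecahydro-1-benzoxepin-6-yl]ethyl}-2,2,5a,7-tetramethyldecahydro-1-benzoxepin-7-ol | O[C@]1(C)CC[C@@H]2OC(C)(C)[C@@H](O[Si](C)(C)C(C)(C)C)CC[C@@]2(C)[C@@H]1CC[C@H]1[C@]2(C)CC[C@H](O[Si](C)(C)C(C)(C)C)C(C)(C)O[C@H]2CC[C@]1(C)O | intermediate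
17 | (3S,5aS,6S,7R,9aS)-6-{2-[(3S,5aS,6S,7S,9aS)-7-acetoxy-3-[(tert-butyldimethylsilyl)oxy]-2,2,5a,7-tetramethyldecahydro-1-benzoxepin-6-yl]ethyl}-3-[(tert-butyldimethylsilyl)oxy]-2,2,5a,7-tetramethyldecahydro-1-benzoxepin-7-yl acetate | CC(=O)O[C@]1(C)CC[C@@H]2OC(C)(C)[C@@H](O[Si](C)(C)C(C)(C)C)CC[C@@]2(C)[C@@H]1CC[C@H]1[C@]2(C)CC[C@H](O[Si](C)(C)C(C)(C)C)C(C)(C)O[C@H]2CC[C@]1(C)OC(C)=O | intermediate
18 | (3S,5aS,6S,7R,9aS)-6-{2-[(3S,5aS,6S,7S,9aS)-7-acetoxy-3-hydroxy-2,2,5a,7-tetramethyldecahydro-1-benzoxepin-6-yl]ethyl}-3-hydroxy-2,2,5a,7-tetramethyldecahydro-1-benzoxepin-7-yl acetate | CC(=O)O[C@]1(C)CC[C@@H]2OC(C)(C)[C@@H](O)CC[C@@]2(C)[C@@H]1CC[C@H]1[C@]2(C)CC[C@H](O)C(C)(C)O[C@H]2CC[C@]1(C)OC(C)=O | intermediate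
19 | (5aS,6S,7R,9aS)-6-{2-[(5aS,6S,7S,9aS)-7-acetoxy-2,2,5a,7-tetramethyl-3-oxodecahydro-1-benzoxepin-6-yl]ethyl}-2,2,5a,7-tetramethyl-3-oxodecahydro-1-benzoxepin-7-yl acetate | CC(=O)O[C@]1(C)CC[C@@H]2OC(C)(C)C(=O)CC[C@@]2(C)[C@@H]1CC[C@H]1[C@]2(C)CCC(=O)C(C)(C)O[C@H]2CC[C@]1(C)OC(C)=O | target

**Step count and risks**

Total step count: 13. Longest linear sequence: 13 steps (geraniol to 19; enone 10 is made once and enters twice, in steps 6 and 8).

Most likely to fail:

Step 4 (proposed new method). The silyl triflate may activate the inner epoxide before the outer one, so the oxygen relay that builds the oxepane is lost. The dianion may attack an epoxide carbon instead of the triflate. Salts carried over from the alkylation may capture the cation. The fallback sets out from 4 and 5 and returns to the route at 8, with each event run as a separate, known reaction. Triflate 4 is exchanged with NaI in acetone at 0 °C into the more robust (2R,3S)-3-{2-[(2S)-3,3-dimethyloxiran-2-yl]ethyl}-2-(iodomethyl)-3-methyloxirane F1. F1 alkylates the dianion of 5 at 0 °C (Weiler γ-alkylation), and acetic acid quench and chromatography give pure keto ester 6. Compound 6 is converted with TBSOTf and Et3N into enol silane 7, which is isolated. Pure 7 is then cyclised with a catalytic amount of TBSOTf and 2,6-di-tert-butyl-4-methylpyridine in CH2Cl2 at −78 °C, the known tandem cyclisation of diepoxide enol silanes, to give 8.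

Step 7. Hydroboration may stall at the alkene flanked by two fully substituted carbons, or hydrogen may be delivered to the wrong face of C-6. The fallback sets out from 10 and returns at 14; it sets C-6 under thermodynamic control. Conjugate addition of benzeneselenol (PhSeSePh, NaBH4, EtOH, 0 °C) to 10 gives (3S,5aS,6S,9aS)-3-[(tert-butyldimethylsilyl)oxy]-2,2,5a-trimethyl-6-[(phenylselanyl)methyl]octahydro-1-benzoxepin-7(2H)-one F2, whose C-6 centre equilibrates to the equatorial side chain. Addition of MeLi in the presence of CeCl3 (THF, −78 °C) from the equatorial face gives (3S,5aS,6S,7R,9aS)-3-[(tert-butyldimethylsilyl)oxy]-2,2,5a,7-tetramethyl-6-[(phenylselanyl)methyl]decahydro-1-benzoxepin-7-ol F3. F3 is the radical precursor in the Giese addition to 10 (Bu3SnH, 2,2'-azobis(2-methylpropionitrile), benzene, 80 °C), which gives 14.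

Step 10. Oxygen capture by the planar tertiary radical may show poor facial selectivity, and reduction of the intermediate hydroperoxide may be incomplete. The fallback sets out from 15 and returns at 16. Epoxidation of 15 with m-chloroperbenzoic acid and NaHCO3 in CH2Cl2 at 0 °C, from the equatorial side as known for exocyclic alkenes with a syn-axial methyl group, gives the spiro-epoxide of 15 (7-methylidene converted into a spiro-oxirane with equatorial oxygen) F4. Opening of F4 at the CH2 carbon with LiEt3BH in THF gives 16.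

Further compounds
F1 | step 4 | (2R,3S)-3-{2-[(2S)-3,3-dimethyloxiran-2-yl]ethyl}-2-(iodomethyl)-3-methyloxirane | IC[C@@H]1O[C@@]1(C)CC[C@@H]1OC1(C)C
F2 | step 7 | (3S,5aS,6S,9aS)-3-[(tert-butyldimethylsilyl)oxy]-2,2,5a-trimethyl-6-[(phenylselanyl)methyl]octahydro-1-benzoxepin-7(2H)-one | O=C1CC[C@@H]2OC(C)(C)[C@@H](O[Si](C)(C)C(C)(C)C)CC[C@@]2(C)[C@@H]1C[Se]c1ccccc1
F3 | step 7 | (3S,5aS,6S,7R,9aS)-3-[(tert-butyldimethylsilyl)oxy]-2,2,5a,7-tetramethyl-6-[(phenylselanyl)methyl]decahydro-1-benzoxepin-7-ol | O[C@]1(C)CC[C@@H]2OC(C)(C)[C@@H](O[Si](C)(C)C(C)(C)C)CC[C@@]2(C)[C@@H]1C[Se]c1ccccc1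
F4 | step 10 | spiro-epoxide of 15 (7-methylidene converted into a spiro-oxirane, oxygen equatorial) | O[C@]1(C)CC[C@@H]2OC(C)(C)[C@@H](O[Si](C)(C)C(C)(C)C)CC[C@@]2(C)[C@@H]1CC[C@H]1[C@]2(C)CC[C@H](O[Si](C)(C)C(C)(C)C)C(C)(C)O[C@H]2CC[C@]1(C3)O3
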